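Start at late times, where the alder run ends. The candidate steps send reagent two ways: reversibly with starting material to target, and one for one with second substrate to second product.

| flask | starting material | second substrate | reagent | free catalyst | remark | time |
|---|---|---|---|---|---|---|
| birch | 0.020 M | 0.040 M | 0.050 M | 5 µM | run made earlier |  |
| alder | 0.020 M | 0.040 M | 0.050 M | 20 µM | run made earlier |  |
| cedar | 0.040 M | 0.040 M | 0.050 M | 10 µM | run made earlier |  |
| flask | 0.020 M | 0.0400 M | 0.0500 M | 10 µM |  | 3.0 h |

- birch (time / h: target / %, starting material / %): 0.333: 17.6, 83.2; 0.500: 22.6, 77.6; 0.833: 32.3, 67.9; 1.00: 35.3, 64.7; 1.50: 40.0, 60.9; 2.50: 44.9, 55.3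
- alder (time / h: target / %, starting material / %): 0.333: 40.2, 59.5; 0.500: 44.2, 56.4; 0.833: 45.7, 54.5; 1.00: 44.5, 57.1; 1.50: 39.5, 61.6; 2.50: 33.0, 65.9
- cedar (time / h: target / %, starting material / %): 0.333: 20.6, 79.7; 0.500: 28.1, 74.6; 1.00: 35.6, 65.8; 1.33: 35.7, 62.4; 2.50: 38.3, 61.8

(each reading ± 1 percentage point)

- candidate steps: starting material + free catalyst <-> catalyst intermediate A; reagent + catalyst intermediate A <-> free catalyst + target; second substrate + free catalyst <-> catalyst intermediate B; reagent + catalyst intermediate B -> free catalyst + second product; second substrate + catalyst intermediate B -> spent catalyst

1. the best time, 3.0 h at the latest, for target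
2. the amount of target, in percent of the starting material charged, at that time
3. earliest time at which at least nineteen twentieths of that best amount are there
4. latest time at which they still are

Read the alder table downwards. In alder, target reads highest, 45.7%, at 0.833 h. In alder's last row it reads 33.0% at 2.50 h, while starting material has climbed back to 65.9%. So in alder, target is turning back into starting material.

Now count reagent in the flask. Its charge of 0.0500 M is less than the 0.0600 M that both claims together ask for, so the charge falls short of paying both in full. After the second substrate's claim, it pays for 50.0% of the starting material.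

My own assumption is that the second substrate's claim is fully paid by alder's last row. Reagent left there is then 0.00340 M. In that alder row, target over starting material, divided by reagent left, reads 147 M⁻¹; call this the late balance.

The flask differs from alder in its catalyst charge, and I assume the balance carries over. Solving it against the same reagent count, my reckoning puts late target in the flask at 33.2%. This concerns the far end, not the peak.

The forecast begins: “The catalyst only sets the clock”. It gives 45.5% at 1.6 h, and a window from 1 h to 2.3 h.

The flask gives 45.2% at 1.39 h, and a window from 0.868 h to 2.27 h. The window opens earlier than forecast.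

    starting material + free catalyst ⇌ catalyst intermediate A (K = 98.0 M⁻¹, k = 32000 M⁻¹ min⁻¹)
    reagent + catalyst intermediate A ⇌ free catalyst + target (K = 1.10, k = 1600 M⁻¹ min⁻¹)
    second substrate + free catalyst ⇌ catalyst intermediate B (K = 43.0 M⁻¹, k = 8600 M⁻¹ min⁻¹)
    reagent + catalyst intermediate B → free catalyst + second product (k = 29000 M⁻¹ min⁻¹)
    second substrate + catalyst intermediate B → spent catalyst (k = 2.50 M⁻¹ min⁻¹)

After 30.0 h the flask holds 30.1% target against my 33.2%, with second substrate at 0% and reagent at 7.98% of its charge. Now take the neighbour flask, charged like the flask but with 0.085 M of reagent. The same late balance, with the larger reagent count, gives 80.9%. That neighbour holds 76.3% target at 3.00 h, with second substrate at 0.0639% and reagent at 35.0% of its charge.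

All runs come from a simulation with made-up constants; noise was put on by code.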